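## Retrosynthetic overview

1. Target ⇐ syn-semihydrogenation of a 14-membered cycloalkyne (C6≡C7), itself closed by ring-closing alkyne metathesis of a tetrahydropyran-bridged bis(methylalkyne).
2. Tetrahydropyran (O between C3 and C13) ⇐ 6-exo opening of a (3S,4S)-epoxide by the C13 hydroxyl, setting C3 and C4; the epoxide comes from Shi epoxidation of the E-C3=C4 alkene.
3. cis-α-Methylene-γ-butyrolactone with C1 and C14 ⇐ key intermolecular indium-mediated carbonyl allylation (C1–C14 bond) of an α-silyloxy aldehyde (C7–C14) with a (2Z)-2-(bromomethyl)enoate (C1–C6, C15–C17).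
4. Aldehyde ⇐ (S)-citronellal (C12), proline aminoxylation (C13), Sharpless epoxidation/LiAlH4 (C8); bromide ⇐ propane-1,3-diol via Wittig olefination, copper-catalysed alkynylation and vinylalumination.
5. Ring order: γ-lactone (key step) → tetrahydropyran → 14-membered carbocycle.

Assumption: cembrane locants are used for late compounds (ring C1–C14; C1 carries C15(=C17H2)–C16(=O)–O–C14; methyls on C4, C8, C12; ether O between C3 and C13); alkoxides and the lithium acetylide formed by simple deprotonation are not numbered separately; commercial (S)-citronellal of high ee is used.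

## Route

Step 1
Reactants: 1 (S)-citronellal, (3S)-3,7-dimethyloct-6-enal
Product: 3 (2R,3S)-3,7-dimethyl-2-[(phenylamino)oxy]oct-6-en-1-ol, via α-anilinooxy aldehyde 2 (not isolated)
Conditions: PhN=O (1.0 equiv), 1 (2 equiv), L-proline (10 mol%), CHCl3, 4 °C; then NaBH4, EtOH, 0 °C
Reagents that add atoms: nitrosobenzene O=Nc1ccccc1
Why: Proline-catalysed enamine α-aminoxylation (organocatalytic nitroso aldol) delivers oxygen to one enamine face under catalyst control, which with L-proline sets C13 as R beside the citronellal-derived C12 centre, and in-situ NaBH4 reduction stops the labile aldehyde from oligomerising.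

Step 2
Reactants: 3 (2R,3S)-3,7-dimethyl-2-[(phenylamino)oxy]oct-6-en-1-ol
Product: 4 (2R,3S)-3,7-dimethyloct-6-ene-1,2-diol
Conditions: Zn dust, AcOH/THF (1:1), rt
Reagents that add atoms: none
Why: Reductive N–O bond cleavage by zinc in acetic acid frees the secondary alcohol without touching the trisubstituted alkene or either stereocentre.

Step 3
Reactants: 4 (2R,3S)-3,7-dimethyloct-6-ene-1,2-diol
Product: 6 (2R,3S)-1-[(4-methoxybenzyl)oxy]-3,7-dimethyloct-6-en-2-ol, via dibutylstannylene acetal 5 (not isolated)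
Conditions: Bu2SnO, toluene, reflux (Dean–Stark); then 4-MeOC6H4CH2Cl, Bu4NI, toluene, 100 °C
Reagents that add atoms: 4-methoxybenzyl chloride COc1ccc(CCl)cc1
Why: Stannylene-acetal-mediated Williamson etherification alkylates the less hindered primary oxygen selectively, which leaves the secondary C13 hydroxyl free for silylation.

Step 4
Reactants: 6 (2R,3S)-1-[(4-methoxybenzyl)oxy]-3,7-dimethyloct-6-en-2-ol
Product: 7 tert-butyl{[(2R,3S)-1-[(4-methoxybenzyl)oxy]-3,7-dimethyloct-6-en-2-yl]oxy}dimethylsilane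
Conditions: t-BuMe2SiOTf, 2,6-lutidine, CH2Cl2, −78 → 0 °C
Reagents that add atoms: tert-butyldimethylsilyl trifluoromethanesulfonate CC(C)(C)[Si](C)(C)OS(=O)(=O)C(F)(F)F
Why: Silylation of the hindered secondary alcohol with the silyl triflate installs a bulky non-chelating α-oxygen substituent that later enforces Felkin–Anh addition at C14.

Step 5
Reactants: 7 tert-butyl{[(2R,3S)-1-[(4-methoxybenzyl)oxy]-3,7-dimethyloct-6-en-2-yl]oxy}dimethylsilane
Product: 9 (2E,6S,7R)-7-[(tert-butyldimethylsilyl)oxy]-8-[(4-methoxybenzyl)oxy]-2,6-dimethyloct-2-en-1-ol, via enal 8 (not isolated)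
Conditions: SeO2 (0.5 equiv), t-BuOOH (3 equiv), salicylic acid (10 mol%), CH2Cl2, rt; then NaBH4, MeOH, 0 °C
Reagents that add atoms: selenium dioxide O=[Se]=O; tert-butyl hydroperoxide CC(C)(C)OO
Why: SeO2 allylic oxidation (ene reaction then 2,3-sigmatropic shift) hydroxylates the E-methyl group of the trisubstituted alkene selectively, and NaBH4 returns any over-oxidised enal to the E-allylic alcohol.

Step 6
Reactants: 9 (2E,6S,7R)-7-[(tert-butyldimethylsilyl)oxy]-8-[(4-methoxybenzyl)oxy]-2,6-dimethyloct-2-en-1-ol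
Product: 10 {(2S,3S)-3-[(3S,4R)-4-[(tert-butyldimethylsilyl)oxy]-5-[(4-methoxybenzyl)oxy]-3-methylpentyl]-2-methyloxiran-2-yl}methanol
Conditions: Ti(OiPr)4 (10 mol%), L-(+)-diethyl tartrate (12 mol%), t-BuOOH (2 equiv), 4 Å MS, CH2Cl2, −20 °C
Reagents that add atoms: tert-butyl hydroperoxide CC(C)(C)OO
Why: Sharpless asymmetric epoxidation of the E-2-methylallylic alcohol is reagent-controlled and with the L-(+)-tartrate ligand gives the (2S,3S)-epoxide, fixing the oxygen-bearing quaternary carbon that becomes C8.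

Step 7
Reactants: 10 {(2S,3S)-3-[(3S,4R)-4-[(tert-butyldimethylsilyl)oxy]-5-[(4-methoxybenzyl)oxy]-3-methylpentyl]-2-methyloxiran-2-yl}methanol
Product: 11 (2R,6S,7R)-7-[(tert-butyldimethylsilyl)oxy]-8-[(4-methoxybenzyl)oxy]-2,6-dimethyloctane-1,2-diol
Conditions: LiAlH4, THF, 0 °C → rt
Reagents that add atoms: none
Why: Hydride opening of the trisubstituted epoxide is an SN2 attack at the less substituted carbon, so the C–O bond of the quaternary carbon is untouched and the tertiary alcohol C8 is obtained as R.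

Step 8
Reactants: 11 (2R,6S,7R)-7-[(tert-butyldimethylsilyl)oxy]-8-[(4-methoxybenzyl)oxy]-2,6-dimethyloctane-1,2-diol
Product: 12 (2R,6S,7R)-7-[(tert-butyldimethylsilyl)oxy]-8-[(4-methoxybenzyl)oxy]-2,6-dimethyl-1,2-bis[(triethylsilyl)oxy]octane
Conditions: Et3SiOTf (2.5 equiv), 2,6-lutidine, CH2Cl2, −78 → 0 °C
Reagents that add atoms: triethylsilyl trifluoromethanesulfonate CC[Si](CC)(CC)OS(=O)(=O)C(F)(F)F
Why: Exhaustive silylation with the reactive silyl triflate protects the tertiary alcohol and turns the primary alcohol into a triethylsilyl ether that can be oxidised directly.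

Step 9
Reactants: 12 (2R,6S,7R)-7-[(tert-butyldimethylsilyl)oxy]-8-[(4-methoxybenzyl)oxy]-2,6-dimethyl-1,2-bis[(triethylsilyl)oxy]octane
Product: 13 (2R,6S,7R)-7-[(tert-butyldimethylsilyl)oxy]-8-[(4-methoxybenzyl)oxy]-2,6-dimethyl-2-[(triethylsilyl)oxy]octanal
Conditions: (COCl)2 (4 equiv), DMSO (8 equiv), CH2Cl2, −78 → −30 °C; then Et3N, −78 → 0 °C
Reagents that add atoms: none
Why: Under Swern conditions the activated dimethyl sulfoxide cleaves only the unhindered primary triethylsilyl ether and oxidises it to the aldehyde, while the tertiary triethylsilyl ether, the TBS ether and the PMB ether survive.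

Step 10
Reactants: 13 (2R,6S,7R)-7-[(tert-butyldimethylsilyl)oxy]-8-[(4-methoxybenzyl)oxy]-2,6-dimethyl-2-[(triethylsilyl)oxy]octanal
Product: 14 (3R,7S,8R)-8-[(tert-butyldimethylsilyl)oxy]-9-[(4-methoxybenzyl)oxy]-3,7-dimethyl-3-[(triethylsilyl)oxy]non-1-yne
Conditions: dimethyl (1-diazo-2-oxopropyl)phosphonate, K2CO3, MeOH, 0 °C → rt
Reagents that add atoms: dimethyl (1-diazo-2-oxopropyl)phosphonate COP(=O)(OC)C(=[N+]=[N-])C(C)=O
Why: Seyferth–Gilbert homologation in the Ohira–Bestmann variant turns the non-enolisable aldehyde into the terminal alkyne under mild base, so the adjacent quaternary centre cannot epimerise.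

Step 11
Reactants: 14 (3R,7S,8R)-8-[(tert-butyldimethylsilyl)oxy]-9-[(4-methoxybenzyl)oxy]-3,7-dimethyl-3-[(triethylsilyl)oxy]non-1-yne
Product: 15 (4R,8S,9R)-9-[(tert-butyldimethylsilyl)oxy]-10-[(4-methoxybenzyl)oxy]-4,8-dimethyl-4-[(triethylsilyl)oxy]dec-2-yne
Conditions: n-BuLi, THF, −78 °C; then MeI, −78 °C → rt
Reagents that add atoms: iodomethane CI
Why: Acetylide alkylation caps the terminal alkyne with the methyl group needed for ring-closing alkyne metathesis.

Step 12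
Reactants: 15 (4R,8S,9R)-9-[(tert-butyldimethylsilyl)oxy]-10-[(4-methoxybenzyl)oxy]-4,8-dimethyl-4-[(triethylsilyl)oxy]dec-2-yne
Product: 16 (2R,3S,7R)-2-[(tert-butyldimethylsilyl)oxy]-3,7-dimethyl-7-[(triethylsilyl)oxy]dec-8-yn-1-ol
Conditions: DDQ, CH2Cl2/pH 7 phosphate buffer (10:1), 0 °C
Reagents that add atoms: none
Why: Oxidative cleavage of the electron-rich PMB ether by DDQ frees the primary alcohol under neutral conditions that leave both silyl ethers and the alkyne intact.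

Step 13
Reactants: 16 (2R,3S,7R)-2-[(tert-butyldimethylsilyl)oxy]-3,7-dimethyl-7-[(triethylsilyl)oxy]dec-8-yn-1-ol
Product: 17 (2R,3S,7R)-2-[(tert-butyldimethylsilyl)oxy]-3,7-dimethyl-7-[(triethylsilyl)oxy]dec-8-ynal
Conditions: Dess–Martin periodinane, CH2Cl2, 0 °C → rt; used without chromatography
Reagents that add atoms: none
Why: Dess–Martin oxidation gives the α-silyloxy aldehyde under non-basic conditions, so the C13 centre does not epimerise.

Step 14
Reactants: 18 propane-1,3-diol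
Product: 19 3-[(tert-butyldimethylsilyl)oxy]propan-1-ol
Conditions: NaH (1.0 equiv), THF, 0 °C → rt; then t-BuMe2SiCl (1.0 equiv)
Reagents that add atoms: tert-butyldimethylsilyl chloride CC(C)(C)[Si](C)(C)Cl
Why: Monosilylation through the poorly soluble monosodium alkoxide gives the mono-TBS ether of the symmetric diol selectively.

Step 15
Reactants: 19 3-[(tert-butyldimethylsilyl)oxy]propan-1-ol
Product: 20 3-[(tert-butyldimethylsilyl)oxy]propanal
Conditions: Dess–Martin periodinane, CH2Cl2, rt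
Reagents that add atoms: none
Why: Dess–Martin oxidation of the primary alcohol gives the β-silyloxy aldehyde without β-elimination.

Step 16
Reactants: 20 3-[(tert-butyldimethylsilyl)oxy]propanal; 21 ethyl 2-(triphenylphosphoranylidene)propanoate
Product: 22 ethyl (2E)-5-[(tert-butyldimethylsilyl)oxy]-2-methylpent-2-enoate
Conditions: CH2Cl2, rt
Reagents that add atoms: none
Why: Wittig olefination with the stabilised ylide gives the E-trisubstituted enoate (E:Z above 95:5), which fixes the geometry of the later C3=C4 alkene.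

Step 17
Reactants: 22 ethyl (2E)-5-[(tert-butyldimethylsilyl)oxy]-2-methylpent-2-enoate
Product: 23 (2E)-5-[(tert-butyldimethylsilyl)oxy]-2-methylpent-2-en-1-ol
Conditions: i-Bu2AlH (2.2 equiv), CH2Cl2, −78 °C
Reagents that add atoms: none
Why: 1,2-Reduction of the conjugated ester by the aluminium hydride gives the allylic alcohol with the alkene geometry unchanged.

Step 18
Reactants: 23 (2E)-5-[(tert-butyldimethylsilyl)oxy]-2-methylpent-2-en-1-ol
Product: 24 {[(3E)-5-bromo-4-methylpent-3-en-1-yl]oxy}(tert-butyl)dimethylsilane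
Conditions: CBr4, PPh3, CH2Cl2, 0 °C
Reagents that add atoms: tetrabromomethane BrC(Br)(Br)Br
Why: Appel bromination converts the primary allylic alcohol into the bromide by SN2 displacement without allylic transposition.

Step 19
Reactants: 24 {[(3E)-5-bromo-4-methylpent-3-en-1-yl]oxy}(tert-butyl)dimethylsilane; 25 prop-1-yn-1-ylmagnesium bromide
Product: 26 tert-butyldimethyl{[(3E)-4-methyloct-3-en-6-yn-1-yl]oxy}silane
Conditions: CuBr·SMe2 (10 mol%), THF, 0 °C → rt
Reagents that add atoms: none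
Why: Copper-catalysed coupling of the alkynyl Grignard reagent at the primary carbon of the allylic bromide (SN2 mode) gives the skipped enyne with the E alkene retained.

Step 20
Reactants: 26 tert-butyldimethyl{[(3E)-4-methyloct-3-en-6-yn-1-yl]oxy}silane
Product: 27 (3E)-4-methyloct-3-en-6-yn-1-ol
Conditions: CSA (10 mol%), MeOH, rt
Reagents that add atoms: none
Why: Acid-catalysed methanolysis removes the primary TBS ether without isomerising the skipped enyne.

Step 21
Reactants: 27 (3E)-4-methyloct-3-en-6-yn-1-ol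
Product: 28 (3E)-4-methyloct-3-en-6-ynal
Conditions: Dess–Martin periodinane, NaHCO3, CH2Cl2, 0 °C; crude product used at once
Reagents that add atoms: none
Why: Buffered Dess–Martin oxidation gives the β,γ-unsaturated aldehyde under neutral conditions that avoid migration of the alkene into conjugation.

Step 22
Reactants: 28 (3E)-4-methyloct-3-en-6-ynal; 29 methyl prop-2-ynoate
Product: 31 methyl (5E)-3-hydroxy-6-methyl-2-methylidenedec-5-en-8-ynoate (racemic), via vinylalane 30 (not isolated)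
Conditions: 29, i-Bu2AlH, N-methylmorpholine N-oxide, THF, 0 °C; then 28, 0 °C → rt
Reagents that add atoms: none
Why: Vinylalumination (conjugate hydroalumination of the propiolate, then addition of the α-aluminoacrylate to the aldehyde) gives the Morita–Baylis–Hillman-type adduct without base, and the new carbinol centre is racemic but is erased in the next step.

Step 23
Reactants: 31 methyl (5E)-3-hydroxy-6-methyl-2-methylidenedec-5-en-8-ynoate
Product: 32 methyl (2Z,5E)-2-(bromomethyl)-6-methyldeca-2,5-dien-8-ynoate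
Conditions: NBS, Me2S, CH2Cl2, 0 °C → rt
Reagents that add atoms: N-bromosuccinimide O=C1CCC(=O)N1Br
Why: Bromination of the Baylis–Hillman alcohol through its alkoxysulfonium salt proceeds by SN2′ attack of bromide and gives the thermodynamically preferred 2Z bromide, in which the chain is cis to CH2Br.

Step 24
Reactants: 17 (2R,3S,7R)-2-[(tert-butyldimethylsilyl)oxy]-3,7-dimethyl-7-[(triethylsilyl)oxy]dec-8-ynal; 32 methyl (2Z,5E)-2-(bromomethyl)-6-methyldeca-2,5-dien-8-ynoate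
Product: 34 (4R,5S)-5-[(1R,2S,6R)-1-[(tert-butyldimethylsilyl)oxy]-2,6-dimethyl-6-[(triethylsilyl)oxy]non-7-yn-1-yl]-3-methylidene-4-[(2E)-3-methylhept-2-en-5-yn-1-yl]oxolan-2-one, via hydroxy ester 33 (not isolated)
Conditions: In powder, THF/H2O (2:1), rt; then PPTS (10 mol%), toluene, 60 °C
Reagents that add atoms: none
Why: Indium-mediated Barbier-type carbonyl allylation joins the two fragments through the γ-carbon of the 2-(methoxycarbonyl)allylindium species in a chair transition state that gives the syn C1/C14 adduct, Felkin–Anh attack anti to the bulky C13 silyloxy group sets C14 as S and C1 as R, and acid-catalysed lactonisation then closes the cis-disubstituted α-methylene-γ-butyrolactone.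

Step 25
Reactants: 34 the lactone of step 24
Product: 35 (4R,5S)-4-{[(2S,3S)-3-(but-2-yn-1-yl)-3-methyloxiran-2-yl]methyl}-5-[(1R,2S,6R)-1-[(tert-butyldimethylsilyl)oxy]-2,6-dimethyl-6-[(triethylsilyl)oxy]non-7-yn-1-yl]-3-methylideneoxolan-2-one
Conditions: ent-Shi ketone (1,2:4,5-di-O-isopropylidene-β-L-erythro-2,3-hexodiulo-2,6-pyranose, 30 mol%), KHSO5 (as 2KHSO5·KHSO4·K2SO4), K2CO3, Bu4NHSO4, MeCN/CH2(OMe)2/aq Na2B4O7 buffer (pH 10.5), 0 °C
Reagents that add atoms: potassium peroxymonosulfate [K+].[O-]S(=O)(=O)OO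
Why: Shi asymmetric epoxidation by the chiral dioxirane attacks only the electron-rich E-trisubstituted alkene through a spiro transition state and, with the L-fructose-derived ketone, gives the (3S,4S)-epoxide, which sets C4 directly and prepares C3 for inversion.

Step 26
Reactants: 35 the epoxide of step 25
Product: 37 (3aR,5R,7R,7aS)-5-[(2S)-2-hydroxyhex-4-yn-2-yl]-7-[(2S,6R)-6-hydroxy-6-methylnon-7-yn-2-yl]-3-methylidenehexahydro-2H-furo[2,3-c]pyran-2-one, via epoxy diol 36 (not isolated)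
Conditions: HF·pyridine, pyridine, THF, 0 °C → rt; then CSA (10 mol%), CH2Cl2, 0 °C
Reagents that add atoms: none
Why: Desilylation frees the C13 hydroxyl, which opens the epoxide in an acid-catalysed 6-exo-tet cyclisation at C3 with inversion, giving the 2,6-cis-tetrahydropyran with C3 as R and the tertiary C4 alcohol as S.

Step 27
Reactants: 37 the tetrahydropyran diol of step 26
Product: 38 (3aR,5R,7R,7aS)-3-methylidene-5-{(2S)-2-[(triethylsilyl)oxy]hex-4-yn-2-yl}-7-{(2S,6R)-6-methyl-6-[(triethylsilyl)oxy]non-7-yn-2-yl}hexahydro-2H-furo[2,3-c]pyran-2-one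
Conditions: Et3SiOTf (3 equiv), 2,6-lutidine, CH2Cl2, −78 → 0 °C
Reagents that add atoms: triethylsilyl trifluoromethanesulfonate CC[Si](CC)(CC)OS(=O)(=O)C(F)(F)F
Why: Silylation of both tertiary alcohols with the silyl triflate removes the protic groups that would deactivate the alkyne metathesis catalyst.

Step 28
Reactants: 38 the bis(triethylsilyl) ether of step 27
Product: 39 (1R,3R,4S,8R,12S,13R,14S)-3,13-epoxy-4,8-bis[(triethylsilyl)oxy]cembr-15(17)-en-6-yn-16,14-olide
Conditions: Mo(≡CC6H4OMe-4)(OSiPh3)3 (10 mol%), 5 Å MS, toluene (2 mM), 80 °C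
Reagents that add atoms: none
Why: Ring-closing alkyne metathesis of the two methyl-capped alkynes, driven by trapping of but-2-yne in the molecular sieves, closes the 14-membered carbocycle without touching the alkene of the lactone.

Step 29
Reactants: 39 the cycloalkyne bis(silyl ether) of step 28
Product: 40 (1R,3R,4S,8R,12S,13R,14S)-3,13-epoxy-4,8-dihydroxycembr-15(17)-en-6-yn-16,14-olide
Conditions: HF·pyridine, pyridine, THF, 0 °C → rt
Reagents that add atoms: none
Why: Fluoride-mediated desilylation liberates both tertiary alcohols under buffered acidic conditions that the α-methylene lactone tolerates.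

Step 30
Reactants: 40 the cycloalkyne diol of step 29
Product: 41 (1R,3R,4S,6Z,8R,12S,13R,14S)-3,13-epoxy-4,8-dihydroxycembra-6,15(17)-dien-16,14-olide (target)
Conditions: H2 (1 atm), Pd/CaCO3 poisoned with Pb(OAc)2, quinoline, EtOAc, rt, stopped after 1 equiv H2
Reagents that add atoms: none
Why: Semihydrogenation over lead-poisoned Pd/CaCO3 (Lindlar reduction) adds hydrogen syn to the cycloalkyne and so gives the 6Z alkene, the poisoned surface binding the alkyne far more strongly than the conjugated exocyclic alkene.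

## Compound list

1 | (S)-citronellal, (3S)-3,7-dimethyloct-6-enal | C[C@@H](CCC=C(C)C)CC=O | starting material
2 | (2R,3S)-3,7-dimethyl-2-[(phenylamino)oxy]oct-6-enal | O=C[C@H](ONc1ccccc1)[C@@H](C)CCC=C(C)C | intermediate
3 | (2R,3S)-3,7-dimethyl-2-[(phenylamino)oxy]oct-6-en-1-ol | OC[C@H](ONc1ccccc1)[C@@H](C)CCC=C(C)C | intermediate
4 | (2R,3S)-3,7-dimethyloct-6-ene-1,2-diol | OC[C@H](O)[C@@H](C)CCC=C(C)C | intermediate
5 | (4R)-2,2-dibutyl-4-[(2S)-6-methylhept-5-en-2-yl]-1,3,2-dioxastannolane | CCCC[Sn]1(CCCC)OC[C@H](O1)[C@@H](C)CCC=C(C)C | intermediate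
6 | (2R,3S)-1-[(4-methoxybenzyl)oxy]-3,7-dimethyloct-6-en-2-ol | COc1ccc(COC[C@H](O)[C@@H](C)CCC=C(C)C)cc1 | intermediate
7 | tert-butyl{[(2R,3S)-1-[(4-methoxybenzyl)oxy]-3,7-dimethyloct-6-en-2-yl]oxy}dimethylsilane | COc1ccc(COC[C@H](O[Si](C)(C)C(C)(C)C)[C@@H](C)CCC=C(C)C)cc1 | intermediate
8 | (2E,6S,7R)-7-[(tert-butyldimethylsilyl)oxy]-8-[(4-methoxybenzyl)oxy]-2,6-dimethyloct-2-enal | COc1ccc(COC[C@H](O[Si](C)(C)C(C)(C)C)[C@@H](C)CC/C=C(\C)C=O)cc1 | intermediate
9 | (2E,6S,7R)-7-[(tert-butyldimethylsilyl)oxy]-8-[(4-methoxybenzyl)oxy]-2,6-dimethyloct-2-en-1-ol | COc1ccc(COC[C@H](O[Si](C)(C)C(C)(C)C)[C@@H](C)CC/C=C(\C)CO)cc1 | intermediate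
10 | {(2S,3S)-3-[(3S,4R)-4-[(tert-butyldimethylsilyl)oxy]-5-[(4-methoxybenzyl)oxy]-3-methylpentyl]-2-methyloxiran-2-yl}methanol | OC[C@]1(C)O[C@H]1CC[C@H](C)[C@@H](O[Si](C)(C)C(C)(C)C)COCc1ccc(OC)cc1 | intermediate
11 | (2R,6S,7R)-7-[(tert-butyldimethylsilyl)oxy]-8-[(4-methoxybenzyl)oxy]-2,6-dimethyloctane-1,2-diol | OC[C@](C)(O)CCC[C@H](C)[C@@H](O[Si](C)(C)C(C)(C)C)COCc1ccc(OC)cc1 | intermediate
12 | (2R,6S,7R)-7-[(tert-butyldimethylsilyl)oxy]-8-[(4-methoxybenzyl)oxy]-2,6-dimethyl-1,2-bis[(triethylsilyl)oxy]octane | CC[Si](CC)(CC)OC[C@](C)(O[Si](CC)(CC)CC)CCC[C@H](C)[C@@H](O[Si](C)(C)C(C)(C)C)COCc1ccc(OC)cc1 | intermediate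
13 | (2R,6S,7R)-7-[(tert-butyldimethylsilyl)oxy]-8-[(4-methoxybenzyl)oxy]-2,6-dimethyl-2-[(triethylsilyl)oxy]octanal | O=C[C@](C)(O[Si](CC)(CC)CC)CCC[C@H](C)[C@@H](O[Si](C)(C)C(C)(C)C)COCc1ccc(OC)cc1 | intermediate
14 | (3R,7S,8R)-8-[(tert-butyldimethylsilyl)oxy]-9-[(4-methoxybenzyl)oxy]-3,7-dimethyl-3-[(triethylsilyl)oxy]non-1-yne | C#C[C@](C)(O[Si](CC)(CC)CC)CCC[C@H](C)[C@@H](O[Si](C)(C)C(C)(C)C)COCc1ccc(OC)cc1 | intermediate
15 | (4R,8S,9R)-9-[(tert-butyldimethylsilyl)oxy]-10-[(4-methoxybenzyl)oxy]-4,8-dimethyl-4-[(triethylsilyl)oxy]dec-2-yne | CC#C[C@](C)(O[Si](CC)(CC)CC)CCC[C@H](C)[C@@H](O[Si](C)(C)C(C)(C)C)COCc1ccc(OC)cc1 | intermediate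
16 | (2R,3S,7R)-2-[(tert-butyldimethylsilyl)oxy]-3,7-dimethyl-7-[(triethylsilyl)oxy]dec-8-yn-1-ol | CC#C[C@](C)(O[Si](CC)(CC)CC)CCC[C@H](C)[C@@H](O[Si](C)(C)C(C)(C)C)CO | intermediate
17 | (2R,3S,7R)-2-[(tert-butyldimethylsilyl)oxy]-3,7-dimethyl-7-[(triethylsilyl)oxy]dec-8-ynal | CC#C[C@](C)(O[Si](CC)(CC)CC)CCC[C@H](C)[C@@H](O[Si](C)(C)C(C)(C)C)C=O | intermediate
18 | propane-1,3-diol | OCCCO | starting material
19 | 3-[(tert-butyldimethylsilyl)oxy]propan-1-ol | CC(C)(C)[Si](C)(C)OCCCO | intermediate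
20 | 3-[(tert-butyldimethylsilyl)oxy]propanal | CC(C)(C)[Si](C)(C)OCCC=O | intermediate
21 | ethyl 2-(triphenylphosphoranylidene)propanoate | CCOC(=O)C(C)=P(c1ccccc1)(c1ccccc1)c1ccccc1 | starting material
22 | ethyl (2E)-5-[(tert-butyldimethylsilyl)oxy]-2-methylpent-2-enoate | CCOC(=O)/C(C)=C/CCO[Si](C)(C)C(C)(C)C | intermediate
23 | (2E)-5-[(tert-butyldimethylsilyl)oxy]-2-methylpent-2-en-1-ol | OC/C(C)=C/CCO[Si](C)(C)C(C)(C)C | intermediate
24 | {[(3E)-5-bromo-4-methylpent-3-en-1-yl]oxy}(tert-butyl)dimethylsilane | BrC/C(C)=C/CCO[Si](C)(C)C(C)(C)C | intermediate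
25 | prop-1-yn-1-ylmagnesium bromide | CC#C[Mg]Br | starting material
26 | tert-butyldimethyl{[(3E)-4-methyloct-3-en-6-yn-1-yl]oxy}silane | CC#CC/C(C)=C/CCO[Si](C)(C)C(C)(C)C | intermediate
27 | (3E)-4-methyloct-3-en-6-yn-1-ol | CC#CC/C(C)=C/CCO | intermediate
28 | (3E)-4-methyloct-3-en-6-ynal | CC#CC/C(C)=C/CC=O | intermediate
29 | methyl prop-2-ynoate | C#CC(=O)OC | starting material
30 | methyl 2-[bis(2-methylpropyl)alumanyl]prop-2-enoate | C=C(C(=O)OC)[Al](CC(C)C)CC(C)C | intermediate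
31 | methyl (5E)-3-hydroxy-6-methyl-2-methylidenedec-5-en-8-ynoate (racemic at C3) | C=C(C(=O)OC)C(O)C/C=C(\C)CC#CC | intermediate
32 | methyl (2Z,5E)-2-(bromomethyl)-6-methyldeca-2,5-dien-8-ynoate | COC(=O)/C(CBr)=C/C/C=C(\C)CC#CC | intermediate
33 | methyl (3R,4S,5R,6S,10R)-5-[(tert-butyldimethylsilyl)oxy]-4-hydroxy-6,10-dimethyl-2-methylidene-3-[(2E)-3-methylhept-2-en-5-yn-1-yl]-10-[(triethylsilyl)oxy]tridec-11-ynoate | COC(=O)C(=C)[C@@H](C/C=C(\C)CC#CC)[C@H](O)[C@H](O[Si](C)(C)C(C)(C)C)[C@@H](C)CCC[C@@](C)(O[Si](CC)(CC)CC)C#CC | intermediate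
34 | (4R,5S)-5-[(1R,2S,6R)-1-[(tert-butyldimethylsilyl)oxy]-2,6-dimethyl-6-[(triethylsilyl)oxy]non-7-yn-1-yl]-3-methylidene-4-[(2E)-3-methylhept-2-en-5-yn-1-yl]oxolan-2-one | C=C1C(=O)O[C@H]([C@H](O[Si](C)(C)C(C)(C)C)[C@@H](C)CCC[C@@](C)(O[Si](CC)(CC)CC)C#CC)[C@@H]1C/C=C(\C)CC#CC | intermediate
35 | (4R,5S)-4-{[(2S,3S)-3-(but-2-yn-1-yl)-3-methyloxiran-2-yl]methyl}-5-[(1R,2S,6R)-1-[(tert-butyldimethylsilyl)oxy]-2,6-dimethyl-6-[(triethylsilyl)oxy]non-7-yn-1-yl]-3-methylideneoxolan-2-one | C=C1C(=O)O[C@H]([C@H](O[Si](C)(C)C(C)(C)C)[C@@H](C)CCC[C@@](C)(O[Si](CC)(CC)CC)C#CC)[C@@H]1C[C@@H]1O[C@@]1(C)CC#CC | intermediate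
36 | (4R,5S)-4-{[(2S,3S)-3-(but-2-yn-1-yl)-3-methyloxiran-2-yl]methyl}-5-[(1R,2S,6R)-1,6-dihydroxy-2,6-dimethylnon-7-yn-1-yl]-3-methylideneoxolan-2-one | C=C1C(=O)O[C@H]([C@H](O)[C@@H](C)CCC[C@@](C)(O)C#CC)[C@@H]1C[C@@H]1O[C@@]1(C)CC#CC | intermediate
37 | (3aR,5R,7R,7aS)-5-[(2S)-2-hydroxyhex-4-yn-2-yl]-7-[(2S,6R)-6-hydroxy-6-methylnon-7-yn-2-yl]-3-methylidenehexahydro-2H-furo[2,3-c]pyran-2-one | C=C1C(=O)O[C@@H]2[C@@H]([C@@H](C)CCC[C@@](C)(O)C#CC)O[C@H](C[C@H]12)[C@@](C)(O)CC#CC | intermediate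
38 | (3aR,5R,7R,7aS)-3-methylidene-5-{(2S)-2-[(triethylsilyl)oxy]hex-4-yn-2-yl}-7-{(2S,6R)-6-methyl-6-[(triethylsilyl)oxy]non-7-yn-2-yl}hexahydro-2H-furo[2,3-c]pyran-2-one | C=C1C(=O)O[C@@H]2[C@@H]([C@@H](C)CCC[C@@](C)(O[Si](CC)(CC)CC)C#CC)O[C@H](C[C@H]12)[C@@](C)(O[Si](CC)(CC)CC)CC#CC | intermediate
39 | (1R,3R,4S,8R,12S,13R,14S)-3,13-epoxy-4,8-bis[(triethylsilyl)oxy]cembr-15(17)-en-6-yn-16,14-olide | C=C1C(=O)O[C@@H]2[C@@H]3O[C@H](C[C@H]12)[C@@](C)(O[Si](CC)(CC)CC)CC#C[C@](C)(O[Si](CC)(CC)CC)CCC[C@@H]3C | intermediate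
40 | (1R,3R,4S,8R,12S,13R,14S)-3,13-epoxy-4,8-dihydroxycembr-15(17)-en-6-yn-16,14-olide | C=C1C(=O)O[C@@H]2[C@@H]3O[C@H](C[C@H]12)[C@@](C)(O)CC#C[C@](C)(O)CCC[C@@H]3C | intermediate
41 | (1R,3R,4S,6Z,8R,12S,13R,14S)-3,13-epoxy-4,8-dihydroxycembra-6,15(17)-dien-16,14-olide (CNP0146755.1) | C=C1C(=O)O[C@@H]2[C@@H]3O[C@H](C[C@H]12)[C@@](C)(O)C/C=C\[C@](C)(O)CCC[C@@H]3C | target

## Step count and risks

Total steps: 30 (steps 1–13 to aldehyde 17, steps 14–23 to bromide 32, steps 24–30 after the union).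
Longest linear sequence: 20 steps (1–13, then 24–30).

Most likely to fail, first: step 24. The hindered α-silyloxy aldehyde may give incomplete Felkin–Anh or syn control in the aqueous Barbier reaction. The fallback sets out from 31 and comes back at 33. Acetylation of 31 (Ac2O, DMAP, pyridine) gives methyl (5E)-3-(acetyloxy)-6-methyl-2-methylidenedec-5-en-8-ynoate F1. Transposing allylic borylation (B2pin2, Pd2(dba)3, toluene, 50 °C) converts it into methyl (2E,5E)-6-methyl-2-[(4,4,5,5-tetramethyl-1,3,2-dioxaborolan-2-yl)methyl]deca-2,5-dien-8-ynoate F2, in which the chain is cis to CH2B. Heating F2 with aldehyde 17 (toluene, 80 °C) is a type 1 allylboration through a closed six-membered transition state, which transfers this geometry into the syn C1/C14 relationship with Felkin selectivity and gives the pinacol borate of the hydroxy ester F3. Hydrolysis of F3 on work-up returns 33 for the usual PPTS lactonisation.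

Second: step 28. Alkyne metathesis at a fully substituted propargylic carbon inside a bridged bicycle may be slow or may oligomerise. The fallback sets out from 34 and comes back at 40, closing the large ring before the tetrahydropyran exists. The flexible diyne 34 is cyclised with the same Mo(≡CC6H4OMe-4)(OSiPh3)3 catalyst to (1R,3E,8R,12S,13R,14S)-13-[(tert-butyldimethylsilyl)oxy]-8-[(triethylsilyl)oxy]cembra-3,15(17)-dien-6-yn-16,14-olide F4. Epoxidation with the ent-Shi ketone and KHSO5 gives the (3S,4S)-3,4-epoxide F5. HF·pyridine then liberates (1R,3S,4S,8R,12S,13R,14S)-3,4-epoxy-8,13-dihydroxycembr-15(17)-en-6-yn-16,14-olide F6, which with CSA undergoes transannular 6-exo opening at C3 to give 40.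

Third: step 30. The exocyclic methylene of the lactone may be reduced along with the hindered cycloalkyne. The fallback sets out from 40 and comes back at 41, masking the acrylate during the hydrogenation. Conjugate addition of Me2NH (THF, 0 °C) to 40 gives the 17-(dimethylamino)-15,17-dihydro Mannich base F7 (C15 epimers). Semihydrogenation over the same poisoned Pd/CaCO3 gives its 6Z alkene F8. MeI forms the trimethylammonium iodide F9, which loses trimethylamine on treatment with aqueous NaHCO3 and regenerates the α-methylene lactone of 41.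

## Further compounds

F1 | step 24 | methyl (5E)-3-(acetyloxy)-6-methyl-2-methylidenedec-5-en-8-ynoate (racemic) | C=C(C(=O)OC)C(OC(C)=O)C/C=C(\C)CC#CC
F2 | step 24 | methyl (2E,5E)-6-methyl-2-[(4,4,5,5-tetramethyl-1,3,2-dioxaborolan-2-yl)methyl]deca-2,5-dien-8-ynoate | COC(=O)/C(CB1OC(C)(C)C(C)(C)O1)=C/C/C=C(\C)CC#CC
F3 | step 24 | 4-O-(4,4,5,5-tetramethyl-1,3,2-dioxaborolan-2-yl) derivative of hydroxy ester 33 | COC(=O)C(=C)[C@@H](C/C=C(\C)CC#CC)[C@H](OB1OC(C)(C)C(C)(C)O1)[C@H](O[Si](C)(C)C(C)(C)C)[C@@H](C)CCC[C@@](C)(O[Si](CC)(CC)CC)C#CC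
F4 | step 28 | (1R,3E,8R,12S,13R,14S)-13-[(tert-butyldimethylsilyl)oxy]-8-[(triethylsilyl)oxy]cembra-3,15(17)-dien-6-yn-16,14-olide | C=C1C(=O)O[C@H]2[C@@H]1C/C=C(\C)CC#C[C@](C)(O[Si](CC)(CC)CC)CCC[C@H](C)[C@H]2O[Si](C)(C)C(C)(C)C
F5 | step 28 | (1R,3S,4S,8R,12S,13R,14S)-3,4-epoxy-13-[(tert-butyldimethylsilyl)oxy]-8-[(triethylsilyl)oxy]cembr-15(17)-en-6-yn-16,14-olide | C=C1C(=O)O[C@H]2[C@@H]1C[C@@H]1O[C@@]1(C)CC#C[C@](C)(O[Si](CC)(CC)CC)CCC[C@H](C)[C@H]2O[Si](C)(C)C(C)(C)C
F6 | step 28 | (1R,3S,4S,8R,12S,13R,14S)-3,4-epoxy-8,13-dihydroxycembr-15(17)-en-6-yn-16,14-olide | C=C1C(=O)O[C@H]2[C@@H]1C[C@@H]1O[C@@]1(C)CC#C[C@](C)(O)CCC[C@H](C)[C@H]2O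
F7 | step 30 | 17-(dimethylamino)-15,17-dihydro derivative of 40 (C15 epimers) | CN(C)CC1C(=O)O[C@@H]2[C@@H]3O[C@H](C[C@H]12)[C@@](C)(O)CC#C[C@](C)(O)CCC[C@@H]3C
F8 | step 30 | 17-(dimethylamino)-15,17-dihydro derivative of 41 (C15 epimers) | CN(C)CC1C(=O)O[C@@H]2[C@@H]3O[C@H](C[C@H]12)[C@@](C)(O)C/C=C\[C@](C)(O)CCC[C@@H]3C
F9 | step 30 | 17-(trimethylammonio)-15,17-dihydro derivative of 41 iodide | C[N+](C)(C)CC1C(=O)O[C@@H]2[C@@H]3O[C@H](C[C@H]12)[C@@](C)(O)C/C=C\[C@](C)(O)CCC[C@@H]3C.[I-]
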